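**Retrosynthesis**
- The target comes from global saponification of a chromene methyl ester carrying an aryl pivalate (the 6-OH is protected as pivalate).
- The pyran ring, the only ring formed, is closed last but one. A racemic o-hydroxybenzylic allylic alcohol undergoes chiral-acid-catalysed dehydrative 6-endo C–O closure, which sets the C2 quaternary ether centre.
- That alcohol comes from ortho-hydroxyalkylation of mono-protected methylhydroquinone with a polyene enal ester.
- The enal ester comes from a Z-selective Still–Gennari HWE of a C12 dialdehyde with an α-homoprenyl phosphonoacetate.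
- The dialdehyde comes from terminal-selective oxidative cleavage of (E,E)-farnesal. Every alkene geometry is set before the key step.

**Assumptions**
- (2E,6E)-Farnesol, the Still–Gennari phosphonoacetate and 5-bromo-2-methylpent-2-ene are purchasable.
- The (S)-configured catalyst is assumed to give the (R) centre; the enantiomeric catalyst is used if the opposite sense is found.

---

**Step 1**
Reactants: 1 (2E,6E)-farnesol
Product: 2 (2E,6E)-farnesal
Conditions: MnO2 (10 equiv), CH2Cl2, rt, 12 h
Reagents that add atoms: none
Why: MnO2 oxidises the allylic alcohol chemoselectively to the enal without isomerising the alkenes (allylic alcohol oxidation).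

**Step 2**
Reactants: 2 farnesal
Product: 3 (2E,6E)-10-bromo-11-hydroxy-3,7,11-trimethyldodeca-2,6-dienal (racemic at C10)
Conditions: NBS (1.05 equiv), THF/H2O 3:1, 0 °C, 1 h
Reagents that add atoms: NBS (O=C1CCC(=O)N1Br), which supplies Br; water (O), which supplies OH
Why: The enal-deactivated C2=C3 and the more hindered C6=C7 react more slowly than the terminal trisubstituted alkene, so bromohydrin formation occurs there (van Tamelen-type terminal bromohydrin).

**Step 3**
Reactants: 3 bromohydrin
Product: 4 (2E,6E)-10,11-epoxy-3,7,11-trimethyldodeca-2,6-dienal (racemic)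
Conditions: K2CO3 (1.5 equiv), MeOH, 0 °C → rt, 1 h
Reagents that add atoms: none (base only; HBr is lost)
Why: Intramolecular SN2 closure of the alkoxide onto the C–Br carbon gives the epoxide (epoxide formation from a halohydrin).

**Step 4**
Reactants: 4 epoxide
Product: 5 (2E,6E)-3,7-dimethyldeca-2,6-dienedial
Conditions: H5IO6 (1.3 equiv), THF/Et2O/H2O, 0 °C → rt, 1 h
Reagents that add atoms: H5IO6 (OI(O)(O)(O)(O)=O) as oxidant and water (O); the new CHO oxygen comes from the epoxide/water
Why: Acid opens the epoxide to the diol, which periodate cleaves to the aldehyde plus acetone (Malaprade-type cleavage), leaving the E-enal and the C6=C7 alkene untouched.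

**Step 5**
Reactants: 6 methyl 2-[bis(2,2,2-trifluoroethoxy)phosphoryl]acetate; 7 5-bromo-2-methylpent-2-ene
Product: 8 methyl 2-[bis(2,2,2-trifluoroethoxy)phosphoryl]-6-methylhept-5-enoate
Conditions: NaH (1.0 equiv), NaI (0.1 equiv), THF/DMF 4:1, 0 °C → 50 °C, 12 h
Reagents that add atoms: none beyond reactant 7 (NaI is a catalyst)
Why: The stabilised phosphonate carbanion is mono-alkylated by the in-situ alkyl iodide (SN2 alkylation).

**Step 6**
Reactants: 5 dialdehyde; 8 α-homoprenyl phosphonate
Product: 9 methyl (2Z,6E,10E)-6,10-dimethyl-2-(4-methylpent-3-en-1-yl)-12-oxododeca-2,6,10-trienoate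
Conditions: 8 (1.1 equiv) + KHMDS (1.05 equiv), 18-crown-6 (3 equiv), THF, −78 °C, 15 min; then 5 (1.0 equiv), −78 °C, 3 h
Reagents that add atoms: none (base and crown ether only)
Why: The saturated aldehyde is far more electrophilic than the β,β-disubstituted enal, and the electron-poor bis(trifluoroethyl) phosphonate under K+/crown conditions gives the kinetic Z-trisubstituted acrylate (ester cis to the chain), as in the target (Still–Gennari HWE).

**Step 7**
Reactants: 10 2-methylbenzene-1,4-diol (methylhydroquinone)
Product: 11 4-hydroxy-3-methylphenyl pivalate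
Conditions: PivCl (0.95 equiv), Et3N (1.1 equiv), CH2Cl2, −20 → 0 °C, 3 h
Reagents that add atoms: PivCl (CC(C)(C)C(=O)Cl)
Why: The OH meta to the methyl is the less hindered one, so it is acylated selectively; this leaves the OH that will become the ring oxygen free, with one open ortho position (selective mono-acylation).

**Step 8**
Reactants: 11 phenol; 9 enal ester
Product: 12 methyl (2Z,6E,10E)-12-hydroxy-12-[2-hydroxy-3-methyl-5-(pivaloyloxy)phenyl]-6,10-dimethyl-2-(4-methylpent-3-en-1-yl)dodeca-2,6,10-trienoate (racemic carbinol)
Conditions: EtMgBr (1.0 equiv), toluene/Et2O, 0 °C, 30 min; then 9 (0.9 equiv), 0 °C → 35 °C, 12 h; quench with pH 7 phosphate buffer, no silica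
Reagents that add atoms: none (EtMgBr only deprotonates; Et is not retained)
Why: The phenoxymagnesium halide delivers the aldehyde to the single free ortho carbon through a six-membered Mg chelate, giving the 1,2-adduct (Casiraghi-type ortho-hydroxyalkylation).

**Step 9**
Reactants: 12 carbinol
Product: 13 methyl (2Z,6E)-9-[(2R)-2,8-dimethyl-6-(pivaloyloxy)-2H-chromen-2-yl]-6-methyl-2-(4-methylpent-3-en-1-yl)nona-2,6-dienoate
Conditions: (S)-N-triflylphosphoramide from (S)-3,3′-bis(2,4,6-triisopropylphenyl)-BINOL (10 mol %), toluene (0.01 M), 4 Å MS, 0 °C, 48 h; Et3N quench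
Reagents that add atoms: none (loss of H2O)
Why: Proposed new method: the chiral acid ionises the racemic carbinol to an o-hydroxyphenyl-allyl cation (o-quinone-methide-type 1-oxatriene), and its H-bonded chiral phosphoramidate ion pair closes the C–O bond 6-endo onto one enantiotopic face of the Me/alkyl terminus, so the long chain lies outward and the methyl inward, giving the (R) quaternary centre stereoconvergently; the closest known reactions are chiral-phosphoric-acid generation and trapping of o-quinone methides from 2-hydroxybenzyl alcohols and confined-acid asymmetric hydroalkoxylation that forms 2-methyl-2-alkyl cyclic ethers.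

**Step 10**
Reactants: 13 chromene ester/pivalate
Product: 14 (R)-sargachromenol, (2Z,6E)-9-[(2R)-6-hydroxy-2,8-dimethyl-2H-chromen-2-yl]-6-methyl-2-(4-methylpent-3-en-1-yl)nona-2,6-dienoic acid
Conditions: LiOH·H2O (8 equiv), THF/MeOH/H2O 3:1:1, 50 °C, 16 h, N2; then NaH2PO4 to pH 4
Reagents that add atoms: LiOH (O[Li]) and water (O)
Why: Saponification removes both the aryl pivalate and the hindered methyl ester; the Z-acrylate, the chromene and the C2 ether centre are base-stable, and the mild acidic workup avoids ionising the tertiary allylic aryl ether (ester hydrolysis).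

---

**Compound list**

| # | Name | SMILES | Role |
|---|---|---|---|
| 1 | (2E,6E)-farnesol | CC(C)=CCC/C(C)=C/CC/C(C)=C/CO | starting material |
| 2 | (2E,6E)-farnesal | CC(C)=CCC/C(C)=C/CC/C(C)=C/C=O | intermediate |
| 3 | terminal bromohydrin (racemic) | CC(C)(O)C(Br)CC/C(C)=C/CC/C(C)=C/C=O | intermediate |
| 4 | 10,11-epoxide (racemic) | CC1(C)OC1CC/C(C)=C/CC/C(C)=C/C=O | intermediate |
| 5 | (2E,6E)-3,7-dimethyldeca-2,6-dienedial | O=CCC/C(C)=C/CC/C(C)=C/C=O | intermediate |
| 6 | methyl bis(2,2,2-trifluoroethyl)phosphonoacetate | COC(=O)CP(=O)(OCC(F)(F)F)OCC(F)(F)F | starting material |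
| 7 | 5-bromo-2-methylpent-2-ene | CC(C)=CCCBr | starting material |
| 8 | α-homoprenyl phosphonoacetate | COC(=O)C(CCC=C(C)C)P(=O)(OCC(F)(F)F)OCC(F)(F)F | intermediate |
| 9 | enal ester (2Z,6E,10E) | CC(C)=CCC/C(=C/CC/C(C)=C/CC/C(C)=C/C=O)C(=O)OC | intermediate |
| 10 | 2-methylhydroquinone | Cc1cc(O)ccc1O | starting material |
| 11 | 4-hydroxy-3-methylphenyl pivalate | Cc1cc(OC(=O)C(C)(C)C)ccc1O | intermediate |
| 12 | o-hydroxybenzylic allylic alcohol (racemic) | CC(C)=CCC/C(=C/CC/C(C)=C/CC/C(C)=C/C(O)c1cc(OC(=O)C(C)(C)C)cc(C)c1O)C(=O)OC | intermediate |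
| 13 | (R)-chromene methyl ester/pivalate | CC(C)=CCC/C(=C/CC/C(C)=C/CC[C@]1(C)C=Cc2cc(OC(=O)C(C)(C)C)cc(C)c2O1)C(=O)OC | intermediate |
| 14 | (R)-sargachromenol | CC(C)=CCC/C(=C/CC/C(C)=C/CC[C@]1(C)C=Cc2cc(O)cc(C)c2O1)C(=O)O | target |

**Total steps:** 10. **Longest linear sequence:** 8 (1→2→3→4→5→9→12→13→14, with 6 + 8 joining at the HWE step).

**Three steps most likely to fail**
1. **Step 9 (the new asymmetric cyclodehydration).** The ee may be low because methyl versus a CH2CH2-alkenyl chain is a weak discriminator, or the ionised chromene may racemise. *Fallback (known chemistry):* make racemic 13 from 11 and 9 by the phenylboronic acid/propionic acid condensation–oxa-6π annulation, then resolve it by preparative chiral-phase SFC/HPLC and carry the (R) enantiomer to Step 10.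
2. **Step 8 (ortho-hydroxyalkylation).** The hindered β,β-disubstituted enal may add poorly, or the labile benzylic allylic alcohol may dehydrate on work-up. *Fallback:* directed ortho-lithiation (s-BuLi/TMEDA) of the MOM ether of 4-TBSO-2-methylphenol, 1,2-addition of the aryllithium to 9, then MOM/TBS removal. This changes the C–C bond formation from phenoxide to aryl-lithium.
3. **Step 6 (chemoselective Z-selective HWE on the dialdehyde).** The enal may compete, or Z-selectivity may be low with the α-homoprenyl phosphonate. *Fallback:* run the same HWE on the mono-aldehyde made from farnesyl acetate (bromohydrin, epoxide, H5IO6), then K2CO3/MeOH deacetylation and MnO2 oxidation to give 9. This reorders the sequence so the enal is unmasked only after the olefination.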